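**Plan**

1. The only ring-forming C–C cut is C7–C8. Germacrane numbers are used: C6 = lactone O–CH, C7 = ring-fusion CH, C8 = CHOH, C11=C13 = exocyclic methylene, C12 = lactone C=O, C14/C15 = the CH2O groups on C10/C4.
2. Enabling feature: C8–OH is homoallylic to C11=C13, so C13–C11–C7 of the five-membered lactone (ring B) is a latent allyl anion. Moving the alkene back to C7=C11 gives an α-(Bu3SnCH2)-butenolide that carries the C8 aldehyde on its C6 side chain.
3. One anti-SE2′ event closes the ten-membered ring A, sets C7 and C8, unveils the α-methylene lactone and leaves C8–OH free. It is therefore the last step, with both esters already in place.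
4. Further cuts: C7=C11 (ring-closing metathesis, ring B), C3–C4 (B-alkyl Suzuki–Miyaura union), C1=C10 (Wittig) and C5–C6 (alkynylation of acrolein). C8=O is masked as an isopropylidene alkene.
5. Forward order: fragment 1 (C1–C3, C8–C10, C14) and fragment 2 (C4–C7, C15) are joined, ring B is closed, tin is installed, the aldehyde is released, and ring A is closed.
6. Stereochemistry: C6 comes from a catalytic asymmetric alkynylation, and C7 and C8 are relayed from C6 in the key step. Both trisubstituted alkenes (cis within ring A, CIP E) come from an E-selective Wittig reaction and a hydroxyl-directed trans-hydroalumination.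

Key step: step 14

Assumption: in step 5 the (R)-BINOL–titanium catalyst is taken to give the (S)-carbinol, by analogy with alkynylzinc additions to other aldehydes; the ligand antipode would be used if the sense were opposite.

Step 1
Reactants: 1 ethyl (triphenylphosphoranylidene)acetate; 2 1-bromo-3-methylbut-2-ene
Product: 4 ethyl 5-methyl-2-(triphenylphosphoranylidene)hex-4-enoate, via phosphonium bromide 3 (not isolated)
Conditions: CHCl3, reflux; then aq NaOH, CH2Cl2, rt
Reagents that add atoms: none
Why: C-alkylation of a stabilised ylide by a primary allylic bromide (SN2), followed by deprotonation of the salt, is the standard way to an α-substituted stabilised ylide and brings in C8, C9 and the isopropylidene mask.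

Step 2
Reactants: 4 ethyl 5-methyl-2-(triphenylphosphoranylidene)hex-4-enoate; 5 acrolein
Product: 6 ethyl (2E)-2-(3-methylbut-2-enyl)penta-2,4-dienoate
Conditions: CH2Cl2, 0 °C to rt
Reagents that add atoms: none
Why: The Wittig reaction of an α-branched stabilised ylide should place the aldehyde residue (C2) trans to the ester carbon (C14) and cis to C9, which is the C1=C10 geometry of ring A.

Step 3
Reactants: 6 ethyl (2E)-2-(3-methylbut-2-enyl)penta-2,4-dienoate
Product: 7 (2E)-2-(3-methylbut-2-enyl)penta-2,4-dien-1-ol
Conditions: iBu2AlH (2.2 equiv), CH2Cl2, −78 °C; Rochelle salt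
Reagents that add atoms: none
Why: 1,2-Reduction of a conjugated ester with iBu2AlH should give the allylic alcohol (C14–OH) without touching the three alkenes or their geometry.

Step 4
Reactants: 7 (2E)-2-(3-methylbut-2-enyl)penta-2,4-dien-1-ol
Product: 8 (2E)-2-(3-methylbut-2-enyl)penta-2,4-dienyl 2-methylpropanoate (fragment 1)
Conditions: iPrCOCl, Et3N, DMAP (cat.), CH2Cl2, 0 °C
Reagents that add atoms: isobutyryl chloride, CC(C)C(=O)Cl
Why: Acylation of the only hydroxyl group installs the C14 isobutyrate before a second primary allylic alcohol exists, so the two esters of the target never compete.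

Step 5
Reactants: 9 tert-butyldimethyl(prop-2-ynyloxy)silane; 5 acrolein
Product: 11 (3S)-6-(tert-butyldimethylsilyloxy)hex-1-en-4-yn-3-ol, via ethyl alkynylzinc 10 (not isolated)
Conditions: ZnEt2 (2 equiv), Cy2NH (cat.), Et2O, rt; (R)-BINOL (20 mol %), Ti(OiPr)4 (50 mol %); then 5, rt; aq work-up
Reagents that add atoms: none
Why: In this catalytic asymmetric alkynylzinc addition (BINOL–Ti(OiPr)4 type, shown for enals including acrolein) the chiral titanium complex shields one aldehyde face, so 1,2-addition sets C6 as (S), the descriptor that becomes (R) once ring B is closed.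

Step 6
Reactants: 11 (3S)-6-(tert-butyldimethylsilyloxy)hex-1-en-4-yn-3-ol
Product: 13 (3S,4Z)-6-(tert-butyldimethylsilyloxy)-5-iodohexa-1,4-dien-3-ol (fragment 2), via cyclic vinylalanate 12 (not isolated)
Conditions: NaAlH2(OCH2CH2OMe)2, THF, 0 °C to rt; then I2, −78 °C
Reagents that add atoms: iodine, [I][I]
Why: In this hydroxyl-directed trans-hydroalumination the C6 alkoxide-bound hydride delivers H to C5 and Al to C4 within a five-membered alanate, and iodinolysis with retention puts iodine (later C3) cis to C6 and C15 trans to it; the silyl ether is too poor a leaving group for β-elimination to the allene at this temperature.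

Step 7
Reactants: 8 fragment 1; 13 fragment 2
Product: 15 (2E,6E,8S)-6-[(tert-butyldimethylsilyloxy)methyl]-8-hydroxy-2-(3-methylbut-2-enyl)deca-2,6,9-trienyl 2-methylpropanoate, via B-alkyl-9-BBN 14 (not isolated)
Conditions: 8, 9-BBN, THF, 0 °C to rt; then 13, PdCl2(dppf) (5 mol %), AsPh3, Cs2CO3, DMF–H2O, rt
Reagents that add atoms: none
Why: 9-BBN should add only to the monosubstituted terminus of the diene (boron on C3), and the B-alkyl Suzuki–Miyaura coupling forms C3–C4 with retention of the iodide geometry, because oxidative addition to the vinyl iodide is much faster than ionisation of the hindered allylic ester by zerovalent palladium.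

Step 8
Reactants: 15 silyl ether
Product: 16 (2E,6E,8S)-8-hydroxy-6-(hydroxymethyl)-2-(3-methylbut-2-enyl)deca-2,6,9-trienyl 2-methylpropanoate
Conditions: Bu4NF, THF, 0 °C
Reagents that add atoms: none
Why: Fluoride cleavage of the primary silyl ether frees C15–OH and leaves the isobutyrate and the C6 stereocenter untouched.

Step 9
Reactants: 16 diol
Product: 17 (2E,6E,8S)-6-(acetoxymethyl)-8-hydroxy-2-(3-methylbut-2-enyl)deca-2,6,9-trienyl 2-methylpropanoate
Conditions: AcCl (1.1 equiv), 2,4,6-collidine, CH2Cl2, −78 °C
Reagents that add atoms: acetyl chloride, CC(=O)Cl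
Why: Low-temperature acetylation with AcCl and collidine discriminates by steric demand, so the primary C15–OH should be acetylated while the secondary bis-allylic C6–OH stays free.

Step 10
Reactants: 17 hydroxy diester; 18 2-(bromomethyl)acrylic acid
Product: 19 (2E,6E,8S)-6-(acetoxymethyl)-8-[2-(bromomethyl)acryloyloxy]-2-(3-methylbut-2-enyl)deca-2,6,9-trienyl 2-methylpropanoate
Conditions: iPrN=C=NiPr, DMAP (5 mol %), CH2Cl2, −20 to 0 °C
Reagents that add atoms: none
Why: Steglich esterification attaches C11, C12 and C13 to O6 with retention at C6; a low temperature and little DMAP keep substitution of the allylic bromide slow.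

Step 11
Reactants: 19 triester
Product: 20 (2E,6E)-6-(acetoxymethyl)-7-[(2R)-4-(bromomethyl)-5-oxo-2,5-dihydrofuran-2-yl]-2-(3-methylbut-2-enyl)hepta-2,6-dienyl 2-methylpropanoate
Conditions: second-generation Hoveyda–Grubbs catalyst (5 mol %), toluene, 60 °C
Reagents that add atoms: none
Why: Ring-closing metathesis of a 2-substituted acrylate of a vinyl carbinol closes ring B (C7=C11); the catalyst loads on the only monosubstituted alkene, five-membered closure outruns all others, and the three trisubstituted alkenes stay spectators.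

Step 12
Reactants: 20 bromomethyl butenolide
Product: 21 (2E,6E)-6-(acetoxymethyl)-2-(3-methylbut-2-enyl)-7-[(2R)-5-oxo-4-(tributylstannylmethyl)-2,5-dihydrofuran-2-yl]hepta-2,6-dienyl 2-methylpropanoate
Conditions: (Bu3Sn)2 (1.1 equiv), Pd2(dba)3 (2.5 mol %), THF, rt
Reagents that add atoms: hexabutyldistannane, CCCC[Sn](CCCC)(CCCC)[Sn](CCCC)(CCCC)CCCC
Why: In this palladium-catalysed stannylation of an allylic halide with a distannane, zerovalent palladium inserts into the C13–Br bond far faster than into the two allylic carboxylates, and tin is delivered to the unhindered primary terminus C13, which keeps C7=C11 conjugated.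

Step 13
Reactants: 21 allylstannane
Product: 23 (2E,6E)-6-(acetoxymethyl)-2-(2-oxoethyl)-7-[(2R)-5-oxo-4-(tributylstannylmethyl)-2,5-dihydrofuran-2-yl]hepta-2,6-dienyl 2-methylpropanoate, via vicinal diol 22 (not isolated)
Conditions: OsO4 (2 mol %), NaIO4, 2,6-lutidine, dioxane–H2O, 0 °C to rt
Reagents that add atoms: osmium tetroxide, O=[Os](=O)(=O)=O; sodium periodate, [Na+].[O-]I(=O)(=O)=O
Why: In this Lemieux–Johnson cleavage OsO4 should pick the only electron-rich alkene (the isopropylidene group), because C1=C10 and C4=C5 are deactivated by allylic acyloxy groups and C7=C11 by the lactone; the buffered neutral medium spares the C–Sn bond and the β,γ-unsaturated aldehyde.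

Step 14
Reactants: 23 stannyl aldehyde
Product: 25 target CNP0312458.1, via difluoroboryl ether 24 (not isolated)
Conditions: BF3·OEt2 (3 equiv), CH2Cl2, −78 °C, slow addition of 23 (final about 1 mM); aq NaHCO3
Reagents that add atoms: none
Why: Proposed new method: BF3 binds the C8 aldehyde, and the C7=C11 π bond of the butenolide, raised in energy by hyperconjugation with the antiperiplanar C13–Sn bond, attacks C8 through C7 in an anti-SE2′ sense, so that C7–C8 forms, the alkene moves to C11=C13 and Bu3SnF leaves. The closest known reaction types are the BF3-promoted allylstannane–aldehyde macrocyclisation and the intermolecular metal-mediated allylation of aldehydes with 3-(bromomethyl)furan-2(5H)-ones; an allylstannane embedded in a butenolide has not been closed onto a tethered aldehyde, and tin is chosen over silicon because the carbonyl-deactivated allyl unit must still react at −78 °C at high dilution. Ring A closes in a 10-exo-trig mode at the carbonyl carbon, with C11 left outside the new ring. C7 is controlled by C6: C8 adds to the butenolide face opposite to the C5 alkenyl substituent, since a same-face approach would eclipse C5 and C8 across C6–C7 of the flat five-membered ring, and this gives the trans ring fusion (7R). C8 is controlled by the type of transition state: ring B locks C6 trans to C13 (an E-crotyl-type donor), which in a closed Zimmerman–Traxler chair (Cr, Zn, In) leads to the anti adduct, the C8 epimer, whereas in the open antiperiplanar transition state of a monodentate Lewis acid only H8 fits under ring B, C9 lies anti to C6 and the O–BF3 group points away from the lactone, which leads to the syn adduct (8R). The step needs cyclisation over oligomerisation (slow addition, high dilution), γ- over α-attack (inherent to SE2′) and survival of the two primary allylic esters and of the β,γ-unsaturated aldehyde, which the low temperature and the absence of protic acid or base should secure.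

**Compound list**

1 | ethyl (triphenylphosphoranylidene)acetate | CCOC(=O)C=P(c1ccccc1)(c1ccccc1)c1ccccc1 | starting material
2 | 1-bromo-3-methylbut-2-ene | CC(C)=CCBr | starting material
3 | (1-ethoxy-5-methyl-1-oxohex-4-en-2-yl)triphenylphosphonium bromide | CCOC(=O)C(CC=C(C)C)[P+](c1ccccc1)(c1ccccc1)c1ccccc1.[Br-] | intermediate
4 | ethyl 5-methyl-2-(triphenylphosphoranylidene)hex-4-enoate | CCOC(=O)C(CC=C(C)C)=P(c1ccccc1)(c1ccccc1)c1ccccc1 | intermediate
5 | acrolein | C=CC=O | starting material
6 | ethyl (2E)-2-(3-methylbut-2-enyl)penta-2,4-dienoate | CCOC(=O)/C(CC=C(C)C)=C/C=C | intermediate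
7 | (2E)-2-(3-methylbut-2-enyl)penta-2,4-dien-1-ol | OC/C(CC=C(C)C)=C/C=C | intermediate
8 | (2E)-2-(3-methylbut-2-enyl)penta-2,4-dienyl 2-methylpropanoate (fragment 1) | CC(C)C(=O)OC/C(CC=C(C)C)=C/C=C | intermediate
9 | tert-butyldimethyl(prop-2-ynyloxy)silane | C#CCO[Si](C)(C)C(C)(C)C | starting material
10 | ethyl[3-(tert-butyldimethylsilyloxy)prop-1-ynyl]zinc | CC[Zn]C#CCO[Si](C)(C)C(C)(C)C | intermediate
11 | (3S)-6-(tert-butyldimethylsilyloxy)hex-1-en-4-yn-3-ol | C=C[C@H](O)C#CCO[Si](C)(C)C(C)(C)C | intermediate
12 | sodium salt of the five-membered cyclic alkenylalanate (ring O6–Al–C4=C5–C6; two 2-methoxyethoxy groups on Al, vinyl on C6, CH2OTBS on C4) | [Na+].C=C[C@@H]1O[Al-](OCCOC)(OCCOC)C(CO[Si](C)(C)C(C)(C)C)=C1 | intermediate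
13 | (3S,4Z)-6-(tert-butyldimethylsilyloxy)-5-iodohexa-1,4-dien-3-ol (fragment 2) | C=C[C@H](O)/C=C(/CO[Si](C)(C)C(C)(C)C)I | intermediate
14 | (2E)-5-(9-borabicyclo[3.3.1]nonan-9-yl)-2-(3-methylbut-2-enyl)pent-2-enyl 2-methylpropanoate | CC(C)C(=O)OC/C(CC=C(C)C)=C/CCB1C2CCCC1CCC2 | intermediate
15 | (2E,6E,8S)-6-[(tert-butyldimethylsilyloxy)methyl]-8-hydroxy-2-(3-methylbut-2-enyl)deca-2,6,9-trienyl 2-methylpropanoate | C=C[C@H](O)/C=C(/CO[Si](C)(C)C(C)(C)C)CC/C=C(/COC(=O)C(C)C)CC=C(C)C | intermediate
16 | (2E,6E,8S)-8-hydroxy-6-(hydroxymethyl)-2-(3-methylbut-2-enyl)deca-2,6,9-trienyl 2-methylpropanoate | C=C[C@H](O)/C=C(/CO)CC/C=C(/COC(=O)C(C)C)CC=C(C)C | intermediate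
17 | (2E,6E,8S)-6-(acetoxymethyl)-8-hydroxy-2-(3-methylbut-2-enyl)deca-2,6,9-trienyl 2-methylpropanoate | C=C[C@H](O)/C=C(/COC(C)=O)CC/C=C(/COC(=O)C(C)C)CC=C(C)C | intermediate
18 | 2-(bromomethyl)acrylic acid | C=C(CBr)C(=O)O | starting material
19 | (2E,6E,8S)-6-(acetoxymethyl)-8-[2-(bromomethyl)acryloyloxy]-2-(3-methylbut-2-enyl)deca-2,6,9-trienyl 2-methylpropanoate | C=C[C@H](OC(=O)C(=C)CBr)/C=C(/COC(C)=O)CC/C=C(/COC(=O)C(C)C)CC=C(C)C | intermediate
20 | (2E,6E)-6-(acetoxymethyl)-7-[(2R)-4-(bromomethyl)-5-oxo-2,5-dihydrofuran-2-yl]-2-(3-methylbut-2-enyl)hepta-2,6-dienyl 2-methylpropanoate | O=C1O[C@H](/C=C(/COC(C)=O)CC/C=C(/COC(=O)C(C)C)CC=C(C)C)C=C1CBr | intermediate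
21 | (2E,6E)-6-(acetoxymethyl)-2-(3-methylbut-2-enyl)-7-[(2R)-5-oxo-4-(tributylstannylmethyl)-2,5-dihydrofuran-2-yl]hepta-2,6-dienyl 2-methylpropanoate | O=C1O[C@H](/C=C(/COC(C)=O)CC/C=C(/COC(=O)C(C)C)CC=C(C)C)C=C1C[Sn](CCCC)(CCCC)CCCC | intermediate
22 | 2,3-dihydroxy-3-methylbutyl analogue of 21 (diol at the former isopropylidene alkene, both carbinol epimers) | O=C1O[C@H](/C=C(/COC(C)=O)CC/C=C(/COC(=O)C(C)C)CC(O)C(C)(C)O)C=C1C[Sn](CCCC)(CCCC)CCCC | intermediate
23 | (2E,6E)-6-(acetoxymethyl)-2-(2-oxoethyl)-7-[(2R)-5-oxo-4-(tributylstannylmethyl)-2,5-dihydrofuran-2-yl]hepta-2,6-dienyl 2-methylpropanoate | O=C1O[C@H](/C=C(/COC(C)=O)CC/C=C(/COC(=O)C(C)C)CC=O)C=C1C[Sn](CCCC)(CCCC)CCCC | intermediate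
24 | O8-difluoroboryl ether of the target | C=C1C(=O)O[C@@H]2/C=C(/COC(C)=O)CC/C=C(/COC(=O)C(C)C)C[C@@H](OB(F)F)[C@@H]12 | intermediate
25 | [(3aR,4R,6E,10E,11aR)-10-(acetoxymethyl)-4-hydroxy-3-methylidene-2-oxo-3a,4,5,8,9,11a-hexahydrocyclodeca[b]furan-6-yl]methyl 2-methylpropanoate | C=C1C(=O)O[C@@H]2/C=C(/COC(C)=O)CC/C=C(/COC(=O)C(C)C)C[C@@H](O)[C@@H]12 | target

**Step count**

Total step count: 14. Longest linear sequence: 12 steps (steps 1–4 and 7–14).

**Steps most likely to fail**

**Step 14 (labelled step).** The open transition state may not be followed, so that facial selection at the aldehyde is lost or reversed. Slow closure may also let oligomerisation, protodestannylation or migration of C1=C10 into conjugation take over.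

The fallback uses known chemistry only and runs from 20 back to 25. Lemieux–Johnson cleavage of the isopropylidene group of 20, under the conditions of step 13, gives bromo aldehyde F1. CrCl2 in THF–DMF at high dilution closes ring A by an intramolecular Nozaki–Hiyama–Kishi-type allylation, whose closed chair should give the trans-fused 8-epi alcohol F2. Dess–Martin periodinane buffered with NaHCO3 erases C8 and gives 8-ketone F3, which is kept cold and reduced at once under Luche conditions (NaBH4, CeCl3·7H2O, MeOH, −78 °C). Hydride should come from the outer face, anti to C6 (Felkin–Anh sense, peripheral attack), which pushes the oxygen under ring B and gives 25.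

**Step 12.** Zerovalent palladium may also ionise the two allylic carboxylates. The allylpalladium complex may lose the C6 hydrogen by β-hydride elimination, or tin may be delivered to C7.

The fallback runs from 19 back to 21 and brings tin in by a radical chain at the acyclic stage, where the allyl shift is degenerate. PhSO2Na in MeOH converts 19 into allyl sulfone F4. Bu3SnH and AIBN in benzene at 80 °C exchange sulfonyl for stannyl by radical addition–fragmentation and give stannylmethyl acrylate F5. Ring-closing metathesis as in step 11 then gives 21.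

**Step 13.** Osmylation may spread to C1=C10, the oxidants may attack the C–Sn bond, and the new aldehyde may slip into conjugation during the aqueous reaction.

The fallback runs from 20 back to 23, with the oxidation done before any tin is present. Ozone (1 equiv, pyridine, CH2Cl2, −78 °C) cleaves the isopropylidene group of 20 to bromo aldehyde F1. HC(OMe)3 and PPTS mask it as dimethyl acetal F6. Stannylation as in step 12 gives stannyl acetal F7, so that no free aldehyde meets palladium and allyltin together. PPTS in wet acetone then releases 23.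

**Further compounds**

F1 | step 14 | (2E,6E)-6-(acetoxymethyl)-7-[(2R)-4-(bromomethyl)-5-oxo-2,5-dihydrofuran-2-yl]-2-(2-oxoethyl)hepta-2,6-dienyl 2-methylpropanoate | O=C1O[C@H](/C=C(/COC(C)=O)CC/C=C(/COC(=O)C(C)C)CC=O)C=C1CBr
F2 | step 14 | C8 epimer of the target (6R,7R,8S) | C=C1C(=O)O[C@@H]2/C=C(/COC(C)=O)CC/C=C(/COC(=O)C(C)C)C[C@H](O)[C@@H]12
F3 | step 14 | 8-oxo analogue of the target (6R,7S) | C=C1C(=O)O[C@@H]2/C=C(/COC(C)=O)CC/C=C(/COC(=O)C(C)C)CC(=O)[C@@H]12
F4 | step 12 | 2-(phenylsulfonylmethyl)acrylate analogue of 19 (8S) | C=C[C@H](OC(=O)C(=C)CS(=O)(=O)c1ccccc1)/C=C(/COC(C)=O)CC/C=C(/COC(=O)C(C)C)CC=C(C)C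
F5 | step 12 | 2-(tributylstannylmethyl)acrylate analogue of 19 (8S) | C=C[C@H](OC(=O)C(=C)C[Sn](CCCC)(CCCC)CCCC)/C=C(/COC(C)=O)CC/C=C(/COC(=O)C(C)C)CC=C(C)C
F6 | step 13 | dimethyl acetal of F1 | O=C1O[C@H](/C=C(/COC(C)=O)CC/C=C(/COC(=O)C(C)C)CC(OC)OC)C=C1CBr
F7 | step 13 | dimethyl acetal of 23 | O=C1O[C@H](/C=C(/COC(C)=O)CC/C=C(/COC(=O)C(C)C)CC(OC)OC)C=C1C[Sn](CCCC)(CCCC)CCCC
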